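**Retrosynthetic overview**
1. C6=O, C7–OH and C8–H go on last, on the finished tetracycle. The sequence is allylic C6–H oxidation, then reductive α-hydroxylation of the C7=C8 bond of 9,13-epoxylabd-7-en-15,16-olide.
2. Key disconnection, C9–O. Spiro carbon C9 of ring B is the tertiary end of a C7–C8–C9 allyl system whose other end is the oxygenated C7. The C13 carbinol oxygen of the preformed lactone ring sits four atoms from C9 (O–C13–C12–C11–C9). Axial C20 on C10 screens the β face of C9.
3. C12–C13 disconnection. The (R)-malic acid dioxolanone enolate (C13–C16, with C13 preset) adds 1,6 to a 9-vinyl-8-en-7-one. The same C7 carbonyl first activates C12 and later leaves as water.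
4. The vinyl enone (rings A and B, C5 and C10) comes from (+)-sclareolide by dehydration, C7 allylic oxidation and 1,4-elimination.
5. Ring order: rings A and B (sclareolide), then the lactone ring (step 8), then the tetrahydrofuran ring (step 9, last).

Key step: step 9

Remark: labdane numbering (C1–C20, α/β with C20 β) is used throughout. The C7 carbinol configuration drawn for the key-step precursor is the expected one but has no consequence, because C7 is planarised on ionisation.

Step 1
Reactants: 1 (+)-sclareolide
Product: 2 methyl (5S,10S)-13,14,15,16-tetranorlabd-8-en-12-oate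
Conditions: conc. H2SO4, MeOH, reflux
Reagents that add atoms: methanol, CO
Why: Acid-catalysed lactone methanolysis followed by E1 dehydration of the tertiary C8 alcohol under equilibrating conditions should funnel the alkene isomers to the tetrasubstituted, thermodynamically preferred C8=C9 olefin, erasing C8 and C9 on purpose while C5 and C10 stay untouched.

Step 2
Reactants: 2 methyl (5S,10S)-13,14,15,16-tetranorlabd-8-en-12-oate
Product: 3 (5S,10S)-13,14,15,16-tetranorlabd-8-en-12-ol
Conditions: LiAlH4, THF, 0 °C to rt
Reagents that add atoms: none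
Why: This is a standard LiAlH4 ester reduction in which the isolated tetrasubstituted alkene is inert and no stereocentre is formed.

Step 3
Reactants: 3 (5S,10S)-13,14,15,16-tetranorlabd-8-en-12-ol
Product: 4 (5S,10S)-13,14,15,16-tetranorlabd-8-en-12-yl methanesulfonate
Conditions: MsCl, Et3N, CH2Cl2, 0 °C
Reagents that add atoms: methanesulfonyl chloride, CS(=O)(=O)Cl
Why: Sulfonylation of an unhindered primary alcohol installs the leaving group needed in step 5 without touching the alkene or any stereocentre.

Step 4
Reactants: 4 (5S,10S)-13,14,15,16-tetranorlabd-8-en-12-yl methanesulfonate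
Product: 5 (5S,10S)-7-oxo-13,14,15,16-tetranorlabd-8-en-12-yl methanesulfonate
Conditions: CrO3, 3,5-dimethylpyrazole, CH2Cl2, −20 °C
Reagents that add atoms: chromium trioxide, O=[Cr](=O)=O
Why: In this CrO3–dimethylpyrazole allylic oxidation the ring methylene C7 is the only unhindered secondary allylic site (C17 is primary, and C11 is deactivated by the neighbouring mesylate-bearing carbon and crowded by C1 and C20), so the conjugated 8-en-7-one should result with no new stereocentre.

Step 5
Reactants: 5 (5S,10S)-7-oxo-13,14,15,16-tetranorlabd-8-en-12-yl methanesulfonate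
Product: 6 (5S,10S)-13,14,15,16-tetranorlabda-8,11-dien-7-one
Conditions: DBU, toluene, rt to 40 °C
Reagents that add atoms: none
Why: In a vinylogous E1cB (1,4-) elimination DBU removes the γ-proton at C11, acidified through the enone, and the extended enolate expels mesylate from C12 to give the linearly conjugated 9-vinyl enone.

Step 6
Reactants: 7 (R)-malic acid; 8 pivalaldehyde
Product: 9 (2R,4R)-2-tert-butyl-5-oxo-1,3-dioxolane-4-acetic acid (cis)
Conditions: p-TsOH (cat.), H2SO4 (cat.), pentane, reflux, water separator; recrystallisation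
Reagents that add atoms: none
Why: Acid-catalysed acetalisation (the self-regeneration-of-stereocentres device) ties the α-hydroxy acid unit into the five-membered dioxolanone, and under equilibration the cis isomer predominates and crystallises, so the carbinol configuration is copied onto the new acetal carbon (2R).

Step 7
Reactants: 9 (2R,4R)-2-tert-butyl-5-oxo-1,3-dioxolane-4-acetic acid (cis); 6 (5S,10S)-13,14,15,16-tetranorlabda-8,11-dien-7-one
Product: 11 [(2R,4R)-2-tert-butyl-5-oxo-4-{2-[(5S,10S)-7-oxo-11,12,13,14,15,16-hexanorlabd-8-en-9-yl]ethyl}-1,3-dioxolan-4-yl]acetic acid (13R in labdane terms), via dilithium enolate-carboxylate 10 (not isolated)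
Conditions: LiN(SiMe3)2 (2.1 equiv), THF, −78 °C; then 6, −78 to −30 °C; 1 M HCl; then DBU, CH2Cl2, rt, acidic wash
Reagents that add atoms: none
Why: In this vinylogous (1,6-) Michael addition the hindered enolate attacks the only unsubstituted acceptor terminus C12 (C9 is fully substituted) from the face anti to the tert-butyl group, so C12 takes the place of the former hydrogen with overall retention (13R), and the DBU treatment returns the extended enolate product to the conjugated C8=C9 enone.

Step 8
Reactants: 11 the adduct acid of step 7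
Product: 13 (7S,13R)-7,13-dihydroxylabd-8-en-15,16-olide (7β-OH), via trihydroxy acid 12 (not isolated)
Conditions: LiBH4 (5 equiv), THF–MeOH, 0 °C to rt; then 1 M HCl to pH 3, rt
Reagents that add atoms: none
Why: In this chemoselective borohydride reduction the activated dioxolanone carbonyl C16 and the C7 ketone are reduced (the latter in the 1,2-mode because C9 is fully substituted, with hydride from the α face giving the 7β-ol) while the lithium carboxylate C15 is inert and the acetal collapses, and acidification then triggers spontaneous γ-lactonisation of O16 onto C15, closing the lactone ring without touching the C13–O bond.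

Step 9
Reactants: 13 (7S,13R)-7,13-dihydroxylabd-8-en-15,16-olide
Product: 15 (9R,13R)-9,13-epoxylabd-7-en-15,16-olide, via ring B allyl cation 14 (not isolated)
Conditions: (1S)-(+)-camphor-10-sulfonic acid (10 mol %), 4 Å MS, CH2Cl2, −20 °C to rt
Reagents that add atoms: none
Why: The Brønsted acid ionises the C7 allylic alcohol (the C13 carbinol, flanked by the two electron-withdrawing arms of the lactone, does not ionise) to the ring B allyl cation 14, whose charge sits on C7 and on the tertiary C9 but not on C8. The C13 hydroxyl, held four atoms away by the C11–C12 tether and pre-organised by the quaternary C13, adds to C9 and the double bond ends up at C7=C8; this is an SN1′ cyclodehydration whose closest known relatives are the acid-induced closures of monoallylic diols of the 4-hydroxy-7,8-dihydro-β-ionol type to theaspirane-type 1-oxaspiro[4.5]dec-6-enes. The tetrahydrofuran ring closes in the 5-exo mode with respect to the allyl π-system (C9 inside the new ring, C8=C7 outside). C9 is the only new stereocentre and is controlled by ring B: the axial C20 methyl on the neighbouring C10 screens the β face, so oxygen enters axially from the α face and C11 becomes equatorial (9R) whichever C7 epimer is used, while C13 keeps its configuration because its C–O bond is never broken. The step needs regioselectivity for C9 over C7 and C8, which is secured by ring size (attack at C7 would give a bridged seven-membered ether) and by the node of the allyl cation at C8, which excludes the six-membered 8,13-ether typical of simple C8 cations. It also needs capture to outrun proton loss to dienes, which low temperature, a non-nucleophilic medium and removal of water by the sieves should favour.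

Step 10
Reactants: 15 (9R,13R)-9,13-epoxylabd-7-en-15,16-olide
Product: 16 (9R,13R)-9,13-epoxy-6-oxolabd-7-en-15,16-olide
Conditions: CrO3, 3,5-dimethylpyrazole, CH2Cl2, −20 °C
Reagents that add atoms: chromium trioxide, O=[Cr](=O)=O
Why: In this allylic oxidation of the theaspirane-to-theaspirone type C6 is the only secondary allylic position (C9 is quaternary, C17 primary), both ether α-carbons are fully substituted and the lactone CH2O is deactivated, so the γ-alkoxy enone should form with C5 remaining trans (its thermodynamic configuration).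

Step 11
Reactants: 16 (9R,13R)-9,13-epoxy-6-oxolabd-7-en-15,16-olide
Product: 18 (5S,7R,8R,9R,10S,13R)-9,13-epoxy-7-hydroxy-6-oxolabdan-15,16-olide (target), via 7-hydroperoxide 17 (not isolated)
Conditions: Mn(dpm)3 (10 mol %), PhSiH3, O2 (1 atm), i-PrOH–CH2Cl2, 0 °C; P(OEt)3; then DBU (cat.), CH2Cl2, 0 °C, Ar
Reagents that add atoms: dioxygen, O=O
Why: In this Mukaiyama-type reductive α-hydroxylation of an enone the manganese hydride should deliver H to C8 axially from the β face, because the α face of C8 lies directly under the axial C9–O bond and the C16 methylene of the spiro-lactone and α-delivery would force C17 into a syn-diaxial clash with C20 (8R, equatorial methyl); the C7 α-keto radical is then trapped by O2, the hydroperoxide is reduced by P(OEt)3, and C7, an enolisable α-ketol carbon, should settle as the equatorial, hydrogen-bonded 7β-alcohol (7R) on brief DBU equilibration, which is too mild to enolise the lactone or disturb trans-fused C5.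

**Compound list**
1 | (+)-sclareolide, (3aR,5aS,9aS,9bR)-3a,6,6,9a-tetramethyldecahydronaphtho[2,1-b]furan-2(1H)-one | C[C@@]1(O3)CC[C@H]2C(C)(C)CCC[C@]2(C)[C@H]1CC3=O | starting material
2 | methyl (5S,10S)-13,14,15,16-tetranorlabd-8-en-12-oate | CC=1CC[C@H]2C(C)(C)CCC[C@]2(C)C=1CC(=O)OC | intermediate
3 | (5S,10S)-13,14,15,16-tetranorlabd-8-en-12-ol | CC=1CC[C@H]2C(C)(C)CCC[C@]2(C)C=1CCO | intermediate
4 | (5S,10S)-13,14,15,16-tetranorlabd-8-en-12-yl methanesulfonate | CC=1CC[C@H]2C(C)(C)CCC[C@]2(C)C=1CCOS(C)(=O)=O | intermediate
5 | (5S,10S)-7-oxo-13,14,15,16-tetranorlabd-8-en-12-yl methanesulfonate | CC=1C(=O)C[C@H]2C(C)(C)CCC[C@]2(C)C=1CCOS(C)(=O)=O | intermediate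
6 | (5S,10S)-13,14,15,16-tetranorlabda-8,11-dien-7-one (9-vinyl enone) | CC=1C(=O)C[C@H]2C(C)(C)CCC[C@]2(C)C=1C=C | intermediate
7 | (R)-malic acid | O[C@H](CC(=O)O)C(=O)O | starting material
8 | pivalaldehyde | CC(C)(C)C=O | starting material
9 | (2R,4R)-2-tert-butyl-5-oxo-1,3-dioxolane-4-acetic acid (cis) | OC(=O)C[C@H]1O[C@@H](C(C)(C)C)OC1=O | intermediate
10 | dilithium enolate-carboxylate of 9 (acetal carbon unchanged) | [Li+].[Li+].[O-]C(=O)CC1=C([O-])O[C@H](C(C)(C)C)O1 | intermediate
11 | 1,6-adduct acid, (2R,4R)-dioxolanone carrying CH2CO2H and the 2-(7-oxo-8-en-9-yl)ethyl chain on C4 (13R) | CC=1C(=O)C[C@H]2C(C)(C)CCC[C@]2(C)C=1CC[C@]3(CC(=O)O)O[C@@H](C(C)(C)C)OC3=O | intermediate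
12 | (7S,13R)-7,13,16-trihydroxylabd-8-en-15-oic acid | CC=1[C@@H](O)C[C@H]2C(C)(C)CCC[C@]2(C)C=1CC[C@](O)(CO)CC(=O)O | intermediate
13 | (7S,13R)-7,13-dihydroxylabd-8-en-15,16-olide (7β-OH) | CC=1[C@@H](O)C[C@H]2C(C)(C)CCC[C@]2(C)C=1CC[C@]3(O)COC(=O)C3 | intermediate
14 | ring B allyl cation (C7–C8–C9, drawn with the charge on C9) | CC1=CC[C@H]2C(C)(C)CCC[C@]2(C)[C+]1CC[C@]3(O)COC(=O)C3 | intermediate
15 | (9R,13R)-9,13-epoxylabd-7-en-15,16-olide | CC1=CC[C@H]2C(C)(C)CCC[C@]2(C)[C@@]12CC[C@@]1(COC(=O)C1)O2 | intermediate
16 | (9R,13R)-9,13-epoxy-6-oxolabd-7-en-15,16-olide | CC1=CC(=O)[C@H]2C(C)(C)CCC[C@]2(C)[C@@]12CC[C@@]1(COC(=O)C1)O2 | intermediate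
17 | 9,13-epoxy-7β-hydroperoxy-6-oxolabdan-15,16-olide | C[C@@H]1[C@@H](OO)C(=O)[C@H]2C(C)(C)CCC[C@]2(C)[C@@]12CC[C@@]1(COC(=O)C1)O2 | intermediate
18 | (5S,7R,8R,9R,10S,13R)-9,13-epoxy-7-hydroxy-6-oxolabdan-15,16-olide | C[C@@H]1[C@@H](O)C(=O)[C@H]2C(C)(C)CCC[C@]2(C)[C@@]12CC[C@@]1(COC(=O)C1)O2 | target

**Total step count:** 11. **Longest linear sequence:** 10 (steps 1–5 and 7–11).

**Steps most likely to fail**

Step 11. Hydrogen-atom delivery to C8 may occur from the wrong face, O2 capture at C7 may be unselective, or plain conjugate reduction may compete. The fallback sets out from 16 and comes back at 18, and it makes the C–H and C–O bonds separately.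
- Radical hydrogenation under argon (Mn(dpm)3, PhSiH3, t-BuOOH, i-PrOH) should give the saturated ketone (8R,9R,13R)-9,13-epoxy-6-oxolabdan-15,16-olide F1, at which stage C8 epimers could be separated.
- Acid-mediated α-acetoxylation with PhI(OAc)2, BF3·OEt2 and AcOH should give 7β-acetoxy-9,13-epoxy-6-oxolabdan-15,16-olide F2. The C6 enol attacks the hypervalent iodine from the α face and acetate displaces iodobenzene with inversion.
- Mild methanolysis (K2CO3, MeOH, 0 °C, acidic work-up) should then release 18.

Step 7. Proton transfer from the α′ (C6) and γ (C17) positions of the dienone may quench the basic enolate, or 1,2-addition and oligomerisation of the dienone may intervene. The fallback sets out from 4 and comes back at 11, and it replaces the conjugate addition by a plain substitution with the C7 oxidation moved later.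
- A Finkelstein exchange (NaI, acetone) should give (5S,10S)-12-iodo-13,14,15,16-tetranorlabd-8-ene F3.
- SN2 alkylation of the dianion 10 with it in THF–DMPU at −78 to −20 °C, again anti to the tert-butyl group, should give the 7-deoxo analogue of the adduct acid F4.
- CrO3–3,5-dimethylpyrazole oxidation of C7 should then deliver 11.

Step 9. Proton loss from the allyl cation to ring B dienes may outrun capture, or acid may dehydrate the C13 carbinol. The fallback sets out from 13 and comes back at 15, and it swaps the free cation for a stereospecific epoxide opening.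
- Hydroxyl-directed epoxidation (VO(acac)2, t-BuOOH, CH2Cl2) should give 8β,9β-epoxy-7β,13-dihydroxylabdan-15,16-olide F5.
- Catalytic camphorsulfonic acid should open it by 5-exo attack of the C13 hydroxyl at C9 with inversion, giving 9α,13-epoxy-7β,8β-dihydroxylabdan-15,16-olide F6.
- 1,1′-Thiocarbonyldiimidazole should convert the cis-diol into the 7,8-cyclic thionocarbonate F7.
- Corey–Winter olefination with hot P(OMe)3 should then give 15.

**Further compounds**
F1 | step 11 | (8R,9R,13R)-9,13-epoxy-6-oxolabdan-15,16-olide | C[C@@H]1CC(=O)[C@H]2C(C)(C)CCC[C@]2(C)[C@@]12CC[C@@]1(COC(=O)C1)O2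
F2 | step 11 | 7β-acetoxy-9,13-epoxy-6-oxolabdan-15,16-olide | C[C@@H]1[C@@H](OC(C)=O)C(=O)[C@H]2C(C)(C)CCC[C@]2(C)[C@@]12CC[C@@]1(COC(=O)C1)O2
F3 | step 7 | (5S,10S)-12-iodo-13,14,15,16-tetranorlabd-8-ene | CC=1CC[C@H]2C(C)(C)CCC[C@]2(C)C=1CCI
F4 | step 7 | 7-deoxo analogue of the adduct acid 11 | CC=1CC[C@H]2C(C)(C)CCC[C@]2(C)C=1CC[C@]3(CC(=O)O)O[C@@H](C(C)(C)C)OC3=O
F5 | step 9 | 8β,9β-epoxy-7β,13-dihydroxylabdan-15,16-olide (13R) | C[C@]1(O5)[C@@H](O)C[C@H]2C(C)(C)CCC[C@]2(C)[C@]15CC[C@]3(O)COC(=O)C3
F6 | step 9 | 9α,13-epoxy-7β,8β-dihydroxylabdan-15,16-olide (13R) | C[C@]1(O)[C@@H](O)C[C@H]2C(C)(C)CCC[C@]2(C)[C@@]12CC[C@@]1(COC(=O)C1)O2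
F7 | step 9 | 7,8-cyclic thionocarbonate of F6 | C[C@]1(OC(=S)O6)[C@@H]6C[C@H]2C(C)(C)CCC[C@]2(C)[C@@]12CC[C@@]1(COC(=O)C1)O2
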